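## Structural features

Amaurone B is a fully substituted cyclohexane, numbered here from the chain-bearing carbon (C1; C2 = CH–CH3; C3 = C(CH3)OH; C4 = CH–OAc; C5 = C(CH3)OH; C6 = CH–OAc), joined through C1 to an all-E 2,6-dimethylhexatriene (C7–C12) whose far end, C12, is bonded to C6′ of a 2′-methoxy-3′,5′-dimethyl-4′-pyranone. All six ring carbons are contiguous stereocentres: the four oxygens (C3–C6) lie on one face and the four carbon substituents (C1 chain, C2, C3 and C5 methyls) on the other, so the C1 chain is trans to the C6 oxygen and cis to the C2 methyl. Two of the centres (C3, C5) are tertiary carbinols that stay free while the secondary hydroxyls beside them (C4, C6) are acetylated, so five oxygens of three kinds must be told apart. The fragile groups are the acetates (hydrolysis, migration to neighbouring hydroxyls), the C6 acetate in particular (β to C1, so it can be eliminated once C1 carries a carbonyl or vinylogous carbonyl group), the light-, acid- and base-sensitive triene, and the α-methoxy-γ-pyranone (strong acid, hard nucleophiles). The real difficulty is to set six contiguous ring stereocentres, two of them quaternary carbinols, as one enantiomer, and then to attach the polyene–pyranone without base or heat. The key step exploits the cis pair C4–O (secondary)/C5–O (tertiary): it is the syn-dihydroxylation pattern of a trisubstituted C4=C5 ring alkene, which is flanked by the C3 and C6 oxygens on the same face and which can be closed from a vinyl group on C3 and an isopropenyl group on C6 without touching a stereocentre.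

## Logic of the disconnections

31 is cut at the C10–C11 single bond between two alkenes, giving 22 and 30. This is the most convergent cut; every alkene geometry is set before the union. The forward coupling must tolerate two acetates, two free tertiary hydroxyls and the methoxypyranone.

30 is traced back through 29 and 28 to 25 and 26, and 25 to 23. The bonds cut are O–CH3, the ring O1′–C2′ acyl–oxygen bond and the C5′–C6′ bond. This reduces the heterocycle to a β-keto ester and an acrylic acid that already carries the E-vinyl iodide. The demands are selective methylation at the lactone carbonyl oxygen and acylation at the amide carbonyl, not at the β-iodo carbon.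

22 is cut at C9=C10 to 21, and 21 at C7=C8 to 19 and 20. Two carbonyl olefinations each give one E-alkene. Both must run without base because 19 has an enolisable C1–H with a β-acetoxy group.

19 goes back to 18, 17 and 16 by adjusting the oxidation level at C7, removing the silyl group and removing the two acetyl groups on O4 and O6. The gain is a tetraol with a single protected primary oxygen. The demand is acetylation of the two secondary hydroxyls in the presence of two tertiary ones.

16 is cut at the C4–O and C5–O bonds to 14. This removes two stereocentres at once. The forward osmylation must occur on the face of the C3 and C6 hydroxyls.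

14 is cut at C4=C5 to 13. The ring disappears and no stereocentre is involved. The forward step only has to cyclise and not oligomerise.

13 goes back to 12 (Si–O), and 12 to 11 by reconnecting C7 and O3 as a five-membered lactone. The lactone ties C1, C2 and C3 into a ring that can relay stereochemistry. The reduction must not trigger retro-aldol cleavage.

11 is cut at C1–C6 to 8 and 9. Two stereocentres are removed. The forward aldol must enter trans to the C2 methyl and be anti (C1/C6).

8 is cut at the vinyl C=C bond to 7, and 7 is taken back to 6 by oxidation level. The aldehyde is non-enolisable, so the only demand is chemoselectivity over the lactone carbonyl.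

6 is traced to 4 through 5 by cutting the lactone acyl–oxygen bond and recognising the acyl carbon as a cleaved terminal alkene. The demand is oxidation of the aldehyde level without touching the primary alcohol, and closure through the tertiary oxygen.

4 is cut at the C1–C2 bond to 2 and 3. The forward opening must occur at the CH–CH3 carbon of the epoxide with inversion.

2 is cut at the two epoxide C–O bonds to 1. The forward epoxidation carries all the absolute stereochemical information of the route.

## Other disconnections considered

Alternative 1: The cut runs through the heterocycle (C3′–C4′ and O1′–C2′), so the pyranone is made last. Heating the trienyl dioxinone A2 (tertiary hydroxyls as trimethylsilyl ethers) would release the acyl(methyl)ketene A3 by cycloreversion. A3 would be trapped in a [4+2] sense by the ynol ether A4 (1-methoxyprop-1-yne) to give A1, the bis(trimethylsilyl) ether of the target, and desilylation would finish.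
- In favour: the methoxy group arrives in place and the regiochemistry is fixed by polarity, so the ambident O-methylation of step 19 is avoided. On this point the alternative is better than the chosen plan.
- Against: about 100–120 °C is needed with the complete triene and both acetates present. A3 could electrocyclise, dimerise or be captured by a hydroxyl, hence two extra protection and deprotection events at hindered tertiary centres. A4 is volatile and must be made. A2 still needs the whole ring, so the stereochemical problem is untouched.
- Comparison: on structure both plans end at the same skeleton, but the chosen plan is convergent at the end. On mechanism a thermal pericyclic cascade stands against a room-temperature palladium cycle that is gentler on the triene. On step economy the two are about equal, since steps 16–19 are traded for dioxinone construction, silylation and desilylation.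

Alternative 2: The cut is at C3–O and C6–O, taken as the two ends of a peroxide bridge. Sensitised photo-oxygenation of the cyclohexa-1,3-diene A6 would add singlet oxygen to C3 and C6 anti to the C1 and C2 substituents and give the endoperoxide A5. A6 would come from thermal disrotatory 6π-electrocyclisation of the (E,Z,E)-triene A7.
- In favour: both C–O bonds form in one suprafacial step, so the C3 and C6 oxygens are necessarily cis. In security of relative configuration this equals the chosen plan. O–O reduction of A5 would give exactly 14, so everything after step 9 would be unchanged. A5 needs far fewer steps than the nine to 14, so on step economy the alternative is clearly better.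
- Against: A7 is achiral and nothing in the sequence carries absolute information, so C1 and C2 would arise as a racemate. The single enantiomer would need a resolution or an asymmetric variant without close analogy. A7 needs a defined triene geometry, A6 could undergo hydrogen shifts or aromatise, and ene reactions at the allylic methyls could compete with the [4+2] addition.
- Comparison: the chosen plan is longer and uses a ruthenium catalyst, but it fixes absolute configuration in step 1 and needs no photochemistry.

Alternative 3: The cut is at C1–C2. The cyclic silyl ketene acetal of the six-membered lactone A9 (acetonide on the C5 and C6 oxygens, (E)-but-2-en-2-yl on the carbinol carbon) would rearrange [3,3] through a boat. This would form C1–C2 and contract the lactone to the cyclohexene carboxylic acid A8.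
- In favour: the ring closes together with both C1 and C2 by chirality transfer. This is better than step 9, which creates no stereocentre. C7 emerges as an acid with no protecting group, which is at least equal to the silyl ether of the chosen plan.
- Against: A9 must already hold three contiguous stereocentres (one quaternary) and an E-trisubstituted alkene, which is a long synthesis of its own. The new alkene is C3=C4, so both oxygens there would have to enter syn to the C5 oxygen, on the concave face of the cis-fused acetonide. That would mean removing the acetonide and using a directed osmylation. The acid must also be reduced to the aldehyde level in the presence of everything else.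
- Comparison: the sigmatropic step has predictable transfer but a demanding substrate, whereas the metathesis has no stereochemical demand at all. On step economy the alternative is probably longer overall.

Key step: step 9

Remarks before the steps:
- Assumption: 20, 23, 26 and 2-(dichloromethyl)-4,4,5,5-tetramethyl-1,3,2-dioxaborolane are taken as catalogue chemicals.
- Epoxide opening: 2 must be opened at its CH–CH3 carbon (C3 of the epoxy alcohol). The fully substituted C2 is not attacked.
- Aldol sense: the C1 carbon substituent and the C6 oxygen are trans on the ring, which corresponds to an anti aldol. A syn aldol would give the C6 epimer. The ring-locked E-enolate of lactone 8 is therefore used.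
- Precursor design: in 13 only the primary oxygen is protected, as a silyl ether, and both allylic hydroxyls are free. No global deprotection then exposes a primary alcohol beside the hydroxyls to be acetylated, and both allylic hydroxyls direct the osmylation.

## Route

Step 1
Reactants: 1 (E)-2-methylbut-2-en-1-ol
Product: 2 [(2S,3S)-2,3-dimethyloxiran-2-yl]methanol
Conditions: Ti(OiPr)4 (10 mol%), L-(+)-diisopropyl tartrate (12 mol%), t-BuOOH, 4 Å molecular sieves, CH2Cl2, −20 °C
Reagents that add atoms: tert-butyl hydroperoxide, CC(C)(C)OO
Why: Sharpless asymmetric epoxidation; with the L-(+)-tartrate the titanium–tartrate–peroxide complex delivers oxygen to the face of the (E)-trisubstituted allylic alcohol that gives the (2S,3S)-epoxide, fixing the future ring C3 (kept) and, after inversion in step 2, ring C2.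

Step 2
Reactants: 2 [(2S,3S)-2,3-dimethyloxiran-2-yl]methanol; 3 allylmagnesium bromide
Product: 4 (2R,3S)-2,3-dimethylhex-5-ene-1,2-diol
Conditions: 3 (3 equiv), CuI (10 mol%), THF, −30 → 0 °C; aq. NH4Cl
Reagents that add atoms: none
Why: Copper-catalysed Grignard opening of a 2,3-epoxy alcohol; the fully substituted epoxide carbon is blocked, so the allyl group attacks the CH–CH3 carbon in an SN2 sense with inversion and sets ring C2, the first equivalent of 3 only deprotonating the hydroxyl.

Step 3
Reactants: 4 (2R,3S)-2,3-dimethylhex-5-ene-1,2-diol
Product: 6 (4S,5R)-5-(hydroxymethyl)-4,5-dimethyloxolan-2-one, via dihydroxy aldehyde 5 (not isolated)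
Conditions: O3, CH2Cl2, −78 °C; PPh3, → rt; then Br2, NaHCO3, MeCN/H2O, 0 °C → rt; then TsOH·H2O (cat.), PhMe, 40 °C
Reagents that add atoms: ozone, [O-][O+]=O
Why: Ozonolysis of the only alkene gives the aldehyde, which closes to cyclic hemiacetals; buffered bromine water oxidises hemiacetals to lactones (the aldose-to-aldonolactone reaction) without touching the primary alcohol, and acid equilibration funnels the material to the more stable five-membered lactone through the tertiary oxygen; no stereocentre is touched.

Step 4
Reactants: 6 (4S,5R)-5-(hydroxymethyl)-4,5-dimethyloxolan-2-one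
Product: 7 (2R,3S)-2,3-dimethyl-5-oxooxolane-2-carbaldehyde
Conditions: Dess–Martin periodinane, NaHCO3, CH2Cl2, 0 °C → rt
Reagents that add atoms: none
Why: Dess–Martin oxidation of a primary alcohol; the aldehyde sits on a fully substituted carbon and can neither enolise nor epimerise.

Step 5
Reactants: 7 (2R,3S)-2,3-dimethyl-5-oxooxolane-2-carbaldehyde
Product: 8 (4S,5S)-5-ethenyl-4,5-dimethyloxolan-2-one
Conditions: Ph3PCH3Br, KOtBu, THF, 0 °C; then 7, −78 → 0 °C
Reagents that add atoms: methyltriphenylphosphonium bromide, C[P+](c1ccccc1)(c1ccccc1)c1ccccc1.[Br-]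
Why: Wittig methylenation of a non-enolisable aldehyde; at low temperature the unstabilised ylide reacts with the aldehyde much faster than with the lactone carbonyl.

Step 6
Reactants: 8 (4S,5S)-5-ethenyl-4,5-dimethyloxolan-2-one; 9 methacrolein
Product: 11 (3R,4S,5S)-5-ethenyl-3-[(1S)-1-hydroxy-2-methylprop-2-en-1-yl]-4,5-dimethyloxolan-2-one, via lithium enolate 10 (not isolated)
Conditions: LiN(iPr)2, THF, −78 °C; 9, −78 °C, 15 min; AcOH, −78 °C
Reagents that add atoms: none
Why: Aldol addition of a lactone lithium enolate; the aldehyde enters anti to the adjacent ring methyl (and the cis vinyl group), which sets ring C1 trans to the C2 methyl, and the ring-locked E(O)-enolate reacts through a chair Zimmerman–Traxler transition state with the isopropenyl group equatorial, which gives the required anti C1/C6 relationship; 1,2-addition to the enal is the kinetic path at −78 °C.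

Step 7
Reactants: 11 (3R,4S,5S)-5-ethenyl-3-[(1S)-1-hydroxy-2-methylprop-2-en-1-yl]-4,5-dimethyloxolan-2-one
Product: 12 (3S,4S,5S,6S)-4-(hydroxymethyl)-2,5,6-trimethylocta-1,7-diene-3,6-diol
Conditions: LiAlH4, THF, −20 → 0 °C; aq. NaOH work-up
Reagents that add atoms: none
Why: Hydride reduction of the lactone to the 1,4-diol frees the primary C7 hydroxyl and the tertiary C3 hydroxyl at once; the low temperature keeps the β-hydroxy lactone from retro-aldol cleavage and no stereocentre is touched.

Step 8
Reactants: 12 (3S,4S,5S,6S)-4-(hydroxymethyl)-2,5,6-trimethylocta-1,7-diene-3,6-diol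
Product: 13 (3S,4S,5S,6S)-4-{[tert-butyl(dimethyl)silyl]oxymethyl}-2,5,6-trimethylocta-1,7-diene-3,6-diol
Conditions: TBSCl (1.05 equiv), imidazole, CH2Cl2, −20 → 0 °C
Reagents that add atoms: tert-butyldimethylsilyl chloride, CC(C)(C)[Si](C)(C)Cl
Why: Silylation of the primary hydroxyl only, which reacts far faster with the bulky silyl chloride than the hindered secondary allylic or the tertiary hydroxyl; this gives the metathesis precursor with both allylic hydroxyls free.

Step 9
Reactants: 13 (3S,4S,5S,6S)-4-{[tert-butyl(dimethyl)silyl]oxymethyl}-2,5,6-trimethylocta-1,7-diene-3,6-diol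
Product: 14 (1R,4S,5S,6S)-5-{[tert-butyl(dimethyl)silyl]oxymethyl}-1,3,6-trimethylcyclohex-2-ene-1,4-diol
Conditions: second-generation Grubbs catalyst RuCl2(=CHPh)(H2IMes)(PCy3) (2 × 5 mol%), CH2Cl2 (0.005 M), 40 °C, argon sparge
Reagents that add atoms: none
Why: Ring-closing olefin metathesis by the Chauvin mechanism: the ruthenium benzylidene exchanges onto the less hindered monosubstituted vinyl group at C3, the new alkylidene adds across the CH2 terminus of the isopropenyl group at C6 in a [2+2] step, and cycloreversion of the ruthenacyclobutane releases the C4=C5 alkene and Ru=CH2, which turns over with loss of ethene. The closest known reaction type is ring-closing metathesis of 1,7-dienes with free allylic hydroxyls to trisubstituted cyclohexenols with second-generation ruthenium carbenes. One ring is closed, the six-membered carbocycle C1–C6, by joining the two alkene carbons that become C4 and C5, and the ring alkene is necessarily cis. No stereocentre is formed or touched; C1, C2, C3 and C6 come in from steps 1, 2 and 6. The only selectivity needed is cyclisation over intermolecular metathesis, and it is secured by high dilution, by the 1,1-disubstituted partner that does not homodimerise, by the six-membered ring size and by the branched backbone with its quaternary carbon that holds the two alkenes close. Only two alkenes are present, so no other ring size can form, and removal of ethene makes the closure irreversible. The free allylic hydroxyls are tolerated by this catalyst and are kept because both are needed as directing groups in step 10.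

Step 10
Reactants: 14 (1R,4S,5S,6S)-5-{[tert-butyl(dimethyl)silyl]oxymethyl}-1,3,6-trimethylcyclohex-2-ene-1,4-diol
Product: 16 (1R,2R,3S,4S,5S,6S)-5-{[tert-butyl(dimethyl)silyl]oxymethyl}-1,3,6-trimethylcyclohexane-1,2,3,4-tetrol, via osmate ester 15 (not isolated)
Conditions: OsO4 (1.05 equiv), TMEDA (1.1 equiv), CH2Cl2, −78 °C; then aq. Na2SO3, THF, 65 °C
Reagents that add atoms: osmium tetroxide, O=[Os](=O)(=O)=O
Why: Hydrogen-bond-directed dihydroxylation: the OsO4·TMEDA adduct accepts hydrogen bonds from the allylic C3 and C6 hydroxyls, which lie on the same face, while the other face is shielded by the C3 methyl and the pseudo-axial C2 methyl, so the concerted [3+2] addition places both new oxygens (C4, C5) cis to the existing ones; sulfite then cleaves the stable osmate ester.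

Step 11
Reactants: 16 (1R,2R,3S,4S,5S,6S)-5-{[tert-butyl(dimethyl)silyl]oxymethyl}-1,3,6-trimethylcyclohexane-1,2,3,4-tetrol
Product: 17 C4,C6-di-O-acetate of 16 (ring numbering of this proposal; C3 and C5 hydroxyls free, configuration as in 16)
Conditions: Ac2O (4 equiv), pyridine, DMAP (0.1 equiv), CH2Cl2, 0 °C → rt
Reagents that add atoms: acetic anhydride, CC(=O)OC(C)=O
Why: Nucleophile-catalysed acylation; the two secondary equatorial hydroxyls react much faster than the two tertiary axial ones, so stopping at the diacetate is a matter of stoichiometry and reaction time.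

Step 12
Reactants: 17 C4,C6-di-O-acetate of 16
Product: 18 primary alcohol: 17 with the silyl ether at C7 replaced by OH
Conditions: HF·pyridine, pyridine, THF, 0 °C → rt
Reagents that add atoms: none
Why: Fluoride cleavage of the primary silyl ether under buffered, weakly acidic conditions, where base-promoted acetyl migration and ester hydrolysis do not occur.

Step 13
Reactants: 18 primary alcohol
Product: 19 aldehyde: C7 of 18 oxidised to CHO (ring configuration unchanged)
Conditions: Dess–Martin periodinane, NaHCO3, CH2Cl2, 0 °C → rt
Reagents that add atoms: none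
Why: Buffered Dess–Martin oxidation gives the aldehyde without base, so neither the α-stereocentre C1 nor the β-acetoxy group at C6 is put at risk; tertiary alcohols are inert.

Step 14
Reactants: 19 aldehyde; 20 2-(triphenyl-λ5-phosphanylidene)propanal
Product: 21 (E)-2-methyl-3-(ring-C1-yl)prop-2-enal (C7=C8 E; ring as in 19)
Conditions: 20 (3 equiv), PhMe, 80 °C
Reagents that add atoms: none
Why: Wittig reaction with a stabilised, weakly basic formyl ylide gives the (E)-2-methyl enal (thermodynamic selectivity of stabilised ylides) without enolising the β-acetoxy aldehyde.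

Step 15
Reactants: 21 (E)-enal
Product: 22 (1E,3E)-dienyl pinacol boronate: pinB–C10H=C9H–C8(CH3)=C7H–ring
Conditions: CrCl2 (8 equiv), Cl2CHBpin (2 equiv), LiI (4 equiv), THF, rt, dark
Reagents that add atoms: 2-(dichloromethyl)-4,4,5,5-tetramethyl-1,3,2-dioxaborolane, CC1(C)OB(OC1(C)C)C(Cl)Cl
Why: Takai–Utimoto-type boryl olefination: halogen exchange and reduction by divalent chromium give a geminal dichromium boryl species that adds to the aldehyde and eliminates anti to give the (E)-alkenyl boronate; the reagent is non-basic and leaves esters, alcohols and the trisubstituted alkene alone.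

Step 16
Reactants: 23 (E)-3-iodo-2-methylprop-2-enoic acid
Product: 25 (E)-3-iodo-N-methoxy-N,2-dimethylprop-2-enamide, via acid chloride 24 (not isolated)
Conditions: (COCl)2, DMF (cat.), CH2Cl2, 0 °C → rt; then MeNH(OMe)·HCl, pyridine, CH2Cl2, 0 °C
Reagents that add atoms: N,O-dimethylhydroxylamine hydrochloride, CNOC.Cl
Why: Acid chloride formation and amidation to the Weinreb amide; neither stage touches the vinyl iodide, whose E geometry is carried through unchanged.

Step 17
Reactants: 26 ethyl 2-methyl-3-oxopentanoate; 25 (E)-3-iodo-N-methoxy-N,2-dimethylprop-2-enamide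
Product: 28 ethyl (E)-7-iodo-2,4,6-trimethyl-3,5-dioxohept-6-enoate, via dianion 27 (not isolated)
Conditions: 26, NaH, THF, 0 °C; n-BuLi, 0 °C; then 25, −78 → 0 °C; aq. NH4Cl
Reagents that add atoms: none
Why: Acylation of a β-keto ester dianion at its more reactive γ-carbon by a Weinreb amide, whose chelated tetrahedral adduct prevents a second addition; the hard carbanion attacks the amide carbonyl and not the β-iodo carbon.

Step 18
Reactants: 28 ethyl (E)-7-iodo-2,4,6-trimethyl-3,5-dioxohept-6-enoate
Product: 29 4-hydroxy-6-[(E)-1-iodoprop-1-en-2-yl]-3,5-dimethyl-2H-pyran-2-one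
Conditions: DBU, PhMe, 80 °C; then 1 M HCl
Reagents that add atoms: none
Why: Base-mediated cyclisation of a 3,5-diketo ester: the C5 enol oxygen closes onto the ester (6-exo-trig lactonisation) with loss of ethanol, and both former stereocentres become sp2 carbons of the hydroxypyranone.

Step 19
Reactants: 29 4-hydroxy-6-[(E)-1-iodoprop-1-en-2-yl]-3,5-dimethyl-2H-pyran-2-one
Product: 30 6-[(E)-1-iodoprop-1-en-2-yl]-2-methoxy-3,5-dimethyl-4H-pyran-4-one
Conditions: MeOTf, CH2Cl2, rt; then aq. NaHCO3
Reagents that add atoms: methyl trifluoromethanesulfonate, COS(=O)(=O)C(F)(F)F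
Why: A hard methylating agent without base alkylates the more basic lactone carbonyl oxygen of a 4-hydroxy-2-pyranone, and loss of the proton from the resulting pyrylium gives the 2-methoxy-4-pyranone and not the 4-methoxy-2-pyranone.

Step 20
Reactants: 22 (1E,3E)-dienyl pinacol boronate; 30 6-[(E)-1-iodoprop-1-en-2-yl]-2-methoxy-3,5-dimethyl-4H-pyran-4-one
Product: 31 amaurone B
Conditions: PdCl2(dppf) (10 mol%), K3PO4 (3 equiv), THF/H2O (5:1), degassed, rt, dark
Reagents that add atoms: none
Why: Suzuki–Miyaura coupling of an alkenyl boronate with an alkenyl iodide; oxidative addition, base-assisted transmetallation and reductive elimination all proceed with retention at both alkenes, so the (E,E,E)-triene is assembled from three geometries set earlier, and room temperature with phosphate as base should spare the acetates.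

## Compound list

1 | (E)-2-methylbut-2-en-1-ol | C/C=C(\C)CO | starting material
2 | [(2S,3S)-2,3-dimethyloxiran-2-yl]methanol | C[C@@H]1O[C@@]1(C)CO | intermediate
3 | allylmagnesium bromide | C=CC[Mg]Br | starting material
4 | (2R,3S)-2,3-dimethylhex-5-ene-1,2-diol | C=CC[C@H](C)[C@@](C)(O)CO | intermediate
5 | (3S,4R)-4,5-dihydroxy-3,4-dimethylpentanal (present as its cyclic hemiacetals) | O=CC[C@H](C)[C@@](C)(O)CO | intermediate (not isolated)
6 | (4S,5R)-5-(hydroxymethyl)-4,5-dimethyloxolan-2-one | O=C1C[C@H](C)[C@](C)(CO)O1 | intermediate
7 | (2R,3S)-2,3-dimethyl-5-oxooxolane-2-carbaldehyde | O=C1C[C@H](C)[C@](C)(C=O)O1 | intermediate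
8 | (4S,5S)-5-ethenyl-4,5-dimethyloxolan-2-one | O=C1C[C@H](C)[C@](C)(C=C)O1 | intermediate
9 | methacrolein (2-methylprop-2-enal) | CC(=C)C=O | starting material
10 | lithium enolate of 8 | [Li+].[O-]C1=C[C@H](C)[C@](C)(C=C)O1 | intermediate (not isolated)
11 | (3R,4S,5S)-5-ethenyl-3-[(1S)-1-hydroxy-2-methylprop-2-en-1-yl]-4,5-dimethyloxolan-2-one | O=C1[C@@H]([C@H](O)C(C)=C)[C@H](C)[C@](C)(C=C)O1 | intermediate
12 | (3S,4S,5S,6S)-4-(hydroxymethyl)-2,5,6-trimethylocta-1,7-diene-3,6-diol | OC[C@@H]([C@H](O)C(C)=C)[C@H](C)[C@@](C)(O)C=C | intermediate
13 | (3S,4S,5S,6S)-4-{[tert-butyl(dimethyl)silyl]oxymethyl}-2,5,6-trimethylocta-1,7-diene-3,6-diol (metathesis precursor) | CC(C)(C)[Si](C)(C)OC[C@@H]([C@H](O)C(C)=C)[C@H](C)[C@@](C)(O)C=C | intermediate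
14 | (1R,4S,5S,6S)-5-{[tert-butyl(dimethyl)silyl]oxymethyl}-1,3,6-trimethylcyclohex-2-ene-1,4-diol (metathesis product) | CC(C)(C)[Si](C)(C)OC[C@@H]1[C@H](C)[C@@](C)(O)C=C(C)[C@H]1O | intermediate
15 | cyclic osmate ester of 14 across C4/C5, TMEDA adduct | CC(C)(C)[Si](C)(C)OC[C@@H]1[C@H](C)[C@@](C)(O)[C@H]2O[Os](=O)(=O)O[C@@]2(C)[C@H]1O.CN(C)CCN(C)C | intermediate (not isolated)
16 | (1R,2R,3S,4S,5S,6S)-5-{[tert-butyl(dimethyl)silyl]oxymethyl}-1,3,6-trimethylcyclohexane-1,2,3,4-tetrol | CC(C)(C)[Si](C)(C)OC[C@@H]1[C@H](C)[C@@](C)(O)[C@@H](O)[C@@](C)(O)[C@H]1O | intermediate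
17 | C4,C6-di-O-acetate of 16 (tertiary C3 and C5 hydroxyls free) | CC(C)(C)[Si](C)(C)OC[C@@H]1[C@H](C)[C@@](C)(O)[C@@H](OC(C)=O)[C@@](C)(O)[C@H]1OC(C)=O | intermediate
18 | primary alcohol (17 without the silyl group) | OC[C@@H]1[C@H](C)[C@@](C)(O)[C@@H](OC(C)=O)[C@@](C)(O)[C@H]1OC(C)=O | intermediate
19 | ring aldehyde (C7 = CHO) | O=C[C@@H]1[C@H](C)[C@@](C)(O)[C@@H](OC(C)=O)[C@@](C)(O)[C@H]1OC(C)=O | intermediate
20 | 2-(triphenyl-λ5-phosphanylidene)propanal | CC(C=O)=P(c1ccccc1)(c1ccccc1)c1ccccc1 | starting material
21 | (E)-2-methyl enal on ring C1 | O=C/C(C)=C/[C@@H]1[C@H](C)[C@@](C)(O)[C@@H](OC(C)=O)[C@@](C)(O)[C@H]1OC(C)=O | intermediate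
22 | (1E,3E)-dienyl pinacol boronate | CC1(C)OB(OC1(C)C)/C=C/C(C)=C/[C@@H]1[C@H](C)[C@@](C)(O)[C@@H](OC(C)=O)[C@@](C)(O)[C@H]1OC(C)=O | intermediate
23 | (E)-3-iodo-2-methylprop-2-enoic acid | OC(=O)/C(C)=C/I | starting material
24 | (E)-3-iodo-2-methylprop-2-enoyl chloride | ClC(=O)/C(C)=C/I | intermediate (not isolated)
25 | (E)-3-iodo-N-methoxy-N,2-dimethylprop-2-enamide | CON(C)C(=O)/C(C)=C/I | intermediate
26 | ethyl 2-methyl-3-oxopentanoate | CCOC(=O)C(C)C(=O)CC | starting material
27 | sodium lithium dianion of 26 | [Na+].[Li+].CCOC([O-])=C(C)C([O-])=CC | intermediate (not isolated)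
28 | ethyl (E)-7-iodo-2,4,6-trimethyl-3,5-dioxohept-6-enoate (C2/C4 epimers and enol forms; both centres become sp2 in step 18) | CCOC(=O)C(C)C(=O)C(C)C(=O)/C(C)=C/I | intermediate
29 | 4-hydroxy-6-[(E)-1-iodoprop-1-en-2-yl]-3,5-dimethyl-2H-pyran-2-one | Cc1c(O)c(C)c(/C(C)=C/I)oc1=O | intermediate
30 | 6-[(E)-1-iodoprop-1-en-2-yl]-2-methoxy-3,5-dimethyl-4H-pyran-4-one | COc1oc(/C(C)=C/I)c(C)c(=O)c1C | intermediate
31 | amaurone B | COc1oc(/C(C)=C/C=C/C(C)=C/[C@@H]2[C@H](C)[C@@](C)(O)[C@@H](OC(C)=O)[C@@](C)(O)[C@H]2OC(C)=O)c(C)c(=O)c1C | target

## Step count and least certain steps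

Total step count: 20. Longest linear sequence: 16 (steps 1–15 and 20); the pyranone branch (steps 16–19) has 4 steps.

**Step 9 (key step).** Initiation at the vinyl group on the quaternary carbinol may be slow, so that intermolecular metathesis competes. As the catalyst ages, ruthenium hydride species may isomerise the free secondary allylic alcohol to a ketone, or the 1,4-diol may sequester the metal. Fallback (masks the sensitive hydroxyl as the acetate it must become anyway): from 13, acetylation (Ac2O, pyridine) of the only secondary hydroxyl should give the C6 acetate of the diene F1. The same ring closure should give the cyclohexenyl acetate F2. Osmylation with OsO4/TMEDA, now directed by the C3 hydroxyl alone, should give the triol monoacetate F3. Acetylation of its single secondary hydroxyl comes back to the route at 17.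

**Step 6.** The facial sense at C1 is secure, but the simple diastereoselectivity at the carbinol carbon may be poor. A lithium lactone enolate discriminates only moderately between equatorial and axial placement of the aldehyde substituent in the chair transition state, and retro-aldol equilibration may erode it further. Fallback (oxidation–reduction in place of direct control): from crude 11 containing its carbinol epimer F4, Dess–Martin oxidation should converge both to the keto lactone F5. A 1,2-selective, non-chelating reduction (NaBH4, CeCl3·7H2O, MeOH, −78 °C) should deliver hydride to the dipole-minimised conformer from the side away from ring C2. This is the anti sense and returns to 11; the minor epimer can be recycled through F5.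

**Step 3.** Oxidation of the hemiacetal mixture may be incomplete, or closure through the primary hydroxyl may give the six-membered lactone and so a regioisomeric mixture. Fallback (protecting-group route): from 4, silylation of the primary hydroxyl (TBSCl, imidazole) should give the silyl ether F6. Ozonolysis (O3; PPh3) can then form only the five-membered lactol F7. Oxidation (TEMPO cat., PhI(OAc)2) should give the silyloxymethyl lactone F8, and Bu4NF comes back to the route at 6.

**Step 14.** At 80 °C the ylide may enolise the α-branched aldehyde, leading to β-elimination of the C6 acetate or epimerisation at C1; the olefination of this hindered aldehyde may also be sluggish. Fallback (metathesis in place of a carbonyl olefination): from 19, non-basic methylenation (Zn, CH2I2, TiCl4, THF) should give the vinylcyclohexane F9. Cross-metathesis with an excess of 9 (second-generation Hoveyda–Grubbs catalyst RuCl2(=CH-C6H4-2-OiPr)(H2IMes), CH2Cl2, 40 °C) should give the E-enal and returns to the route at 21.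

**Step 20.** Aqueous base may hydrolyse an acetate or move it to a neighbouring hydroxyl, the dienyl boronate may protodeboronate, and the triene may isomerise during a slow coupling. Fallback (base-free Stille coupling with reversed roles): from 21, iodo-olefination (CrCl2, CHI3, THF, 0 °C) should give the (1E,3E)-dienyl iodide F10. From 30, stannylation (Me3SnSnMe3, Pd(PPh3)4, PhMe, 80 °C) should give the pyranone alkenylstannane F11. Coupling of F10 and F11 (Pd2(dba)3, AsPh3, CuI, DMF, rt) comes back to the route at 31.

## Further compounds

F1 | step 9 | C6 acetate of 13 | CC(C)(C)[Si](C)(C)OC[C@@H]([C@H](OC(C)=O)C(C)=C)[C@H](C)[C@@](C)(O)C=C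
F2 | step 9 | C6 acetate of 14 | CC(C)(C)[Si](C)(C)OC[C@@H]1[C@H](C)[C@@](C)(O)C=C(C)[C@H]1OC(C)=O
F3 | step 9 | C6 monoacetate of 16 | CC(C)(C)[Si](C)(C)OC[C@@H]1[C@H](C)[C@@](C)(O)[C@@H](O)[C@@](C)(O)[C@H]1OC(C)=O
F4 | step 6 | (3R,4S,5S)-5-ethenyl-3-[(1R)-1-hydroxy-2-methylprop-2-en-1-yl]-4,5-dimethyloxolan-2-one | O=C1[C@@H]([C@@H](O)C(C)=C)[C@H](C)[C@](C)(C=C)O1
F5 | step 6 | (3R,4S,5S)-5-ethenyl-4,5-dimethyl-3-(2-methylprop-2-enoyl)oxolan-2-one | O=C1[C@@H](C(=O)C(C)=C)[C@H](C)[C@](C)(C=C)O1
F6 | step 3 | (2R,3S)-1-{[tert-butyl(dimethyl)silyl]oxy}-2,3-dimethylhex-5-en-2-ol | C=CC[C@H](C)[C@@](C)(O)CO[Si](C)(C)C(C)(C)C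
F7 | step 3 | (4S,5R)-5-{[tert-butyl(dimethyl)silyl]oxymethyl}-4,5-dimethyloxolan-2-ol (anomer mixture) | OC1C[C@H](C)[C@](C)(CO[Si](C)(C)C(C)(C)C)O1
F8 | step 3 | (4S,5R)-5-{[tert-butyl(dimethyl)silyl]oxymethyl}-4,5-dimethyloxolan-2-one | O=C1C[C@H](C)[C@](C)(CO[Si](C)(C)C(C)(C)C)O1
F9 | step 14 | vinylcyclohexane (C7 = CH=CH2; ring as in 19) | C=C[C@@H]1[C@H](C)[C@@](C)(O)[C@@H](OC(C)=O)[C@@](C)(O)[C@H]1OC(C)=O
F10 | step 20 | (1E,3E)-dienyl iodide (ring as in 21) | I/C=C/C(C)=C/[C@@H]1[C@H](C)[C@@](C)(O)[C@@H](OC(C)=O)[C@@](C)(O)[C@H]1OC(C)=O
F11 | step 20 | 2-methoxy-3,5-dimethyl-6-[(E)-1-(trimethylstannyl)prop-1-en-2-yl]-4H-pyran-4-one | COc1oc(/C(C)=C/[Sn](C)(C)C)c(C)c(=O)c1C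
A1 | alternative 1 | bis(trimethylsilyl) ether of amaurone B | COc1oc(/C(C)=C/C=C/C(C)=C/[C@@H]2[C@H](C)[C@@](C)(O[Si](C)(C)C)[C@@H](OC(C)=O)[C@@](C)(O[Si](C)(C)C)[C@H]2OC(C)=O)c(C)c(=O)c1C
A2 | alternative 1 | 2,2,5-trimethyl-6-trienyl-4H-1,3-dioxin-4-one (tertiary hydroxyls as trimethylsilyl ethers) | CC1(C)OC(=O)C(C)=C(O1)/C(C)=C/C=C/C(C)=C/[C@@H]2[C@H](C)[C@@](C)(O[Si](C)(C)C)[C@@H](OC(C)=O)[C@@](C)(O[Si](C)(C)C)[C@H]2OC(C)=O
A3 | alternative 1 | trienoyl(methyl)ketene | O=C=C(C)C(=O)/C(C)=C/C=C/C(C)=C/[C@@H]2[C@H](C)[C@@](C)(O[Si](C)(C)C)[C@@H](OC(C)=O)[C@@](C)(O[Si](C)(C)C)[C@H]2OC(C)=O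
A4 | alternative 1 | 1-methoxyprop-1-yne | COC#CC
A5 | alternative 2 | bicyclic endoperoxide (2,3-dioxabicyclo[2.2.2]octene) | CC(C)(C)[Si](C)(C)OC[C@@H]2[C@H](C)[C@@]3(C)OO[C@@H]2C(C)=C3
A6 | alternative 2 | cis-5-(silyloxymethyl)-1,3,6-trimethylcyclohexa-1,3-diene | CC(C)(C)[Si](C)(C)OC[C@@H]1[C@H](C)C(C)=CC(C)=C1
A7 | alternative 2 | (E,Z,E)-silyloxy triene | CC(C)(C)[Si](C)(C)OC/C=C/C(C)=C\C(C)=C\C
A8 | alternative 3 | cyclohexene carboxylic acid acetonide | OC(=O)[C@@H]2[C@H](C)C(C)=C[C@@]3(C)OC(C)(C)O[C@@H]23
A9 | alternative 3 | six-membered lactone acetonide with (E)-but-2-en-2-yl group on the carbinol carbon | O=C1C[C@@H]2OC(C)(C)O[C@]2(C)[C@@H](O1)/C(C)=C/C
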